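**Plan**

1. Retrosynthesis cuts the C6–C7 bond together with the lactone C12–O bond, giving an acyclic C6 epoxy aldehyde / C13 allylic bromide. The enabling feature is that C7 is the γ-carbon of the 2-(methoxycarbonyl)allyl unit C13–C11(C12)–C7, and C6 is a carbinol carbon 1,4 to the C12 carbonyl, so one bond is shared by the ten-membered carbocycle and the γ-lactone ring.
2. The seco chain is cut further at C7–C11 (Morita–Baylis–Hillman), C9–C10 (Stille), C1=C10 (Wittig), C2–C3 (allylboration) and C3–C4 (formylation of a vinyl iodide); the C8 ester is attached last from a separately made epoxy acid.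
3. Forward: but-2-yn-1-ol gives C4–C6; the chain grows to C3, C1, C10/C14, C9–C7, then C11–C13. The C4–C5 oxirane is made first; the ten-membered ring and the lactone then form in one operation; the side-chain oxirane arrives ready-made.
4. Stereochemistry: C3 by reagent-controlled allylboration; C4/C5 by hydroxyl-directed epoxidation of the Z-allylic alcohol; C8/C9 by asymmetric epoxidation and inverting acetate opening at C9; C6/C7 in the ring closure under control of C5 and C8; side chain by asymmetric epoxidation of angelyl alcohol.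
5. Alkene geometry: Z-C4=C5 from trans-hydroalumination/iodination; ring-cis C1=C10 from a Z-selective iodo-Wittig reaction and a stereoretentive Stille coupling; the Z-allylic bromide from SN2' bromination.

Key step: step 21

Assumption: the configurations are read exactly as written, which means a 4,5-cis-epoxide (C3 and C6 on the same side of the oxirane) and a ring-cis C1=C10 bond. Locants C1–C14 below are germacrane locants of the target (C12 lactone carbonyl, C13 exocyclic methylene, C14 ester carbon).

**Route**

Step 1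
Reactants: 1 angelic acid, (Z)-2-methylbut-2-enoic acid
Product: 2 angelyl alcohol, (Z)-2-methylbut-2-en-1-ol
Conditions: LiAlH4, Et2O, 0 °C
Reagents that add atoms: none
Why: Metal hydride reduction of the carboxylic acid to the primary allylic alcohol; the hindered trisubstituted alkene is not attacked, so the Z geometry should be kept.

Step 2
Reactants: 2 angelyl alcohol
Product: 3 (2R,3S)-(2,3-dimethyloxiran-2-yl)methanol
Conditions: Ti(OiPr)4 (cat.), D-(−)-diethyl tartrate (cat.), t-BuOOH, 4 Å MS, CH2Cl2, −20 °C
Reagents that add atoms: tert-butyl hydroperoxide, CC(C)(C)OO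
Why: Sharpless asymmetric epoxidation of a trisubstituted Z-allylic alcohol; the D-(−)-tartrate complex should deliver oxygen to the face that gives the (2R,3S)-epoxy alcohol, and the cis relation of CH2OH and the C3 methyl comes from the alkene.

Step 3
Reactants: 3 (2R,3S)-(2,3-dimethyloxiran-2-yl)methanol
Product: 4 (2S,3S)-2,3-dimethyloxirane-2-carboxylic acid
Conditions: TEMPO (cat.), PhI(OAc)2, MeCN/H2O, rt
Reagents that add atoms: water, O
Why: Oxoammonium (TEMPO) oxidation takes the primary alcohol through the aldehyde hydrate to the acid without opening the epoxide; the α-carbon is quaternary and cannot epimerize.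

Step 4
Reactants: 5 but-2-yn-1-ol
Product: 7 (Z)-3-iodobut-2-en-1-ol, via cyclic alkenylalanate 6 (not isolated)
Conditions: NaAlH2(OCH2CH2OMe)2, THF, 0 °C to rt; then I2, −78 °C
Reagents that add atoms: iodine, [I][I]
Why: Hydroxyl-directed trans-hydroalumination places aluminium on the distal alkyne carbon in a five-membered alanate, and iodinolysis with retention should give the Z-vinyl iodide, which fixes the later cis relation of C3 and C6 across C4–C5.

Step 5
Reactants: 7 (Z)-3-iodobut-2-en-1-ol
Product: 8 (Z)-3-iodobut-2-enyl 4-methoxybenzyl ether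
Conditions: NaH, 4-methoxybenzyl chloride, Bu4NI (cat.), THF, 0 °C to rt
Reagents that add atoms: 4-methoxybenzyl chloride, COc1ccc(CCl)cc1
Why: Williamson etherification of the primary alkoxide; the vinyl iodide is inert to these conditions.

Step 6
Reactants: 8 (Z)-3-iodobut-2-enyl 4-methoxybenzyl ether
Product: 10 (Z)-4-[(4-methoxybenzyl)oxy]-2-methylbut-2-enal, via Z-vinyllithium 9 (not isolated)
Conditions: t-BuLi (2 equiv), Et2O, −78 °C; then DMF; H2O
Reagents that add atoms: N,N-dimethylformamide, CN(C)C=O
Why: Iodine–lithium exchange with retention of alkene geometry (the vinyllithium is held by the allylic ether oxygen) followed by formylation should give the Z-enal that supplies C3.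

Step 7
Reactants: 10 (Z)-4-[(4-methoxybenzyl)oxy]-2-methylbut-2-enal
Product: 11 (2Z,4R)-1-[(4-methoxybenzyl)oxy]-3-methylhepta-2,6-dien-4-ol
Conditions: (+)-B-methoxydiisopinocampheylborane, allylmagnesium bromide, Et2O, −78 °C; then 10, −78 °C; NaOH, H2O2
Reagents that add atoms: allylmagnesium bromide, C=CC[Mg]Br (allyl group, delivered through (+)-B-allyldiisopinocampheylborane made in the flask)
Why: Brown allylboration through a six-membered chair transition state; the isopinocampheyl groups of the (+)-reagent should direct allyl to the Re face of the enal and set C3 as (R) by reagent control.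

Step 8
Reactants: 11 (2Z,4R)-1-[(4-methoxybenzyl)oxy]-3-methylhepta-2,6-dien-4-ol
Product: 12 (1R)-1-[(2S,3R)-3-{[(4-methoxybenzyl)oxy]methyl}-2-methyloxiran-2-yl]but-3-en-1-ol (C3 carbinol, C4–C5 cis-epoxide)
Conditions: mCPBA, NaHCO3, CH2Cl2, 0 °C
Reagents that add atoms: 3-chloroperoxybenzoic acid, OOC(=O)c1cccc(Cl)c1
Why: Hydroxyl-directed peracid epoxidation; allylic 1,3-strain between C3 and the cis CH2OPMB group holds H3 in the alkene plane, so the hydrogen-bonded peracid should add on the hydroxyl face and give the threo 3-hydroxy-4,5-cis-epoxide (4S,5R), the trisubstituted alkene reacting much faster than the terminal one.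

Step 9
Reactants: 12 epoxy alcohol
Product: 13 C3 O-tert-butyldimethylsilyl ether of 12
Conditions: TBSOTf, 2,6-lutidine, CH2Cl2, −78 °C
Reagents that add atoms: tert-butyldimethylsilyl triflate, CC(C)(C)[Si](C)(C)OS(=O)(=O)C(F)(F)F
Why: Silylation of the hindered secondary alcohol with the silyl triflate, buffered with lutidine at low temperature so that the epoxide is not opened.

Step 10
Reactants: 13 silyl ether
Product: 14 C1 aldehyde, (3R)-3-(tert-butyldimethylsilyloxy)-3-(oxiranyl)propanal with the epoxide and PMB ether of 12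
Conditions: OsO4 (cat.), NaIO4, 2,6-lutidine, dioxane/H2O, rt
Reagents that add atoms: sodium periodate, [Na+].[O-][I](=O)(=O)=O
Why: Lemieux–Johnson oxidative cleavage of the only alkene left; this avoids ozone, which could attack the PMB ether.

Step 11
Reactants: 14 aldehyde
Product: 15 methyl (Z)-2-iodo-5-(tert-butyldimethylsilyloxy)-5-(oxiranyl)pent-2-enoate (C1=C10; iodine on C10 cis to the C2 methylene)
Conditions: Ph3P=CHCO2Me, N-iodosuccinimide, CH2Cl2, −20 °C; then K2CO3, 14, rt
Reagents that add atoms: methyl (triphenylphosphoranylidene)acetate, COC(=O)C=P(c1ccccc1)(c1ccccc1)c1ccccc1; N-iodosuccinimide, O=C1CCC(=O)N1I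
Why: Wittig reaction of the α-iodo stabilized ylide formed in the flask; such halo ylides should give the Z-α-iodoenoate, the geometry needed for the ring-cis C1=C10 bond.

Step 12
Reactants: 15 Z-α-iodoenoate; 16 (E)-3-(tributylstannyl)prop-2-en-1-ol
Product: 17 methyl (2E)-2-[(E)-3-hydroxyprop-1-enyl]pent-2-enoate carrying the C3 silyl ether, C4–C5 epoxide and C6 PMB ether of 15 (C9 cis to C2; C8=C9 E; C7 is CH2OH)
Conditions: Pd(PPh3)4 (cat.), CuI, DMF, rt
Reagents that add atoms: none
Why: Stille coupling proceeds with retention at both sp2 carbons, so C9 should take the place of iodine cis to C2; the free allylic hydroxyl is tolerated.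

Step 13
Reactants: 17 dienol
Product: 18 (8S,9S)-8,9-trans-epoxide of 17 (2,3-epoxy alcohol with C7 as CH2OH)
Conditions: Ti(OiPr)4 (cat.), L-(+)-diethyl tartrate (cat.), t-BuOOH, 4 Å MS, CH2Cl2, −20 °C
Reagents that add atoms: tert-butyl hydroperoxide, CC(C)(C)OO
Why: Sharpless asymmetric epoxidation of the E-allylic alcohol; the L-(+)-tartrate complex should set the (8S,9S)-epoxide by reagent control, and only the alkene allylic to the free hydroxyl reacts, the enoate being inert.

Step 14
Reactants: 18 epoxy alcohol
Product: 19 C7 aldehyde of 18 (2,3-epoxy aldehyde)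
Conditions: Dess–Martin periodinane, NaHCO3, CH2Cl2, 0 °C
Reagents that add atoms: none
Why: Dess–Martin oxidation of the primary alcohol under buffered conditions; the α-carbon is an epoxide carbon and should not epimerize.

Step 15
Reactants: 19 epoxy aldehyde
Product: 20 Baylis–Hillman adduct, methyl 2-[hydroxy(oxiranyl)methyl]acrylate unit at C7 (both C7 epimers)
Conditions: methyl acrylate (excess), DABCO, rt
Reagents that add atoms: methyl acrylate, C=CC(=O)OC
Why: Morita–Baylis–Hillman reaction: the ammonium enolate from DABCO and methyl acrylate adds to the electron-poor epoxy aldehyde; the new C7 centre is uncontrolled and need not be, since it is lost in step 17.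

Step 16
Reactants: 20 Baylis–Hillman adduct
Product: 21 (8S,9R)-9-acetoxy-7,8-diol (C7 epimers), C11=C13 acrylate intact
Conditions: Ti(OiPr)4 (1.5 equiv), AcOH, CH2Cl2, 0 °C to rt
Reagents that add atoms: acetic acid, CC(=O)O
Why: Titanium-mediated opening of a 2,3-epoxy alcohol: the titanium alkoxide of the C7 hydroxyl activates the oxirane and acetate should attack the distal, allylic carbon C9 by SN2 with inversion, giving the erythro 8-hydroxy-9-acetate with C8 unchanged.

Step 17
Reactants: 21 acetoxy diol
Product: 22 (Z)-allylic bromide, methyl (Z)-2-(bromomethyl)alk-2-enoate unit C13–C11=C7 (C8 cis to CH2Br), free C8 hydroxyl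
Conditions: N-bromosuccinimide, Me2S, CH2Cl2, 0 °C to rt
Reagents that add atoms: N-bromosuccinimide, O=C1CCC(=O)N1Br
Why: Corey–Kim-type bromination with allylic transposition (SN2'): the alkoxysulfonium salt of the Baylis–Hillman alcohol is displaced by bromide at C13 to give the conjugated Z-bromide, both C7 epimers converging, while the non-allylic C8 hydroxyl is not substituted.

Step 18
Reactants: 22 hydroxy bromide
Product: 23 C8 O-triethylsilyl ether of 22
Conditions: TESOTf, 2,6-lutidine, CH2Cl2, −78 °C
Reagents that add atoms: triethylsilyl triflate, CC[Si](CC)(CC)OS(=O)(=O)C(F)(F)F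
Why: Fast low-temperature silylation turns the C8 oxygen into a non-leaving, non-nucleophilic ether before the γ-hydroxy bromide can cyclize to a dihydrofuran.

Step 19
Reactants: 23 silyl ether bromide
Product: 24 C6 primary alcohol (PMB removed)
Conditions: DDQ, CH2Cl2/pH 7 buffer, 0 °C
Reagents that add atoms: none
Why: Oxidative cleavage of the PMB ether by DDQ (benzylic hydride abstraction, hydrolysis of the oxocarbenium ion); silyl ethers, acetate, epoxide and allylic bromide should be inert.

Step 20
Reactants: 24 alcohol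
Product: 25 seco aldehyde: C6 epoxy aldehyde with C13 allylic bromide
Conditions: Dess–Martin periodinane, NaHCO3, CH2Cl2, 0 °C
Reagents that add atoms: none
Why: Dess–Martin oxidation of the 2,3-epoxy alcohol to the epoxy aldehyde under neutral conditions that leave the allylic bromide untouched.

Step 21
Reactants: 25 seco aldehyde
Product: 27 6,12-lactone with C8 triethylsilyl ether and C3 tert-butyldimethylsilyl ether, via ten-membered hydroxy ester 26 (not isolated)
Conditions: CrCl2 (10 equiv), THF, rt, slow addition of 25 (final 2 mM); aq. NH4Cl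
Reagents that add atoms: none
Why: Two equivalents of CrCl2 reduce the C13–Br bond to a 2-(methoxycarbonyl)allylchromium species (trivalent chromium), which adds through its γ-carbon C7 to the C6 aldehyde in a closed six-membered chair transition state (Cr–O–C6–C7–C11–C13), moving the double bond to C11=C13; the chromium alkoxide on C6 then attacks the C12 methyl ester and expels methoxide. The closest known reaction type is the intramolecular Nozaki–Hiyama–Kishi (chromium Barbier) allylation–lactonization of ω-formyl 2-(bromomethyl)alk-2-enoates, established for ten-membered germacranolides including 4,5-epoxy aldehydes. The ten-membered carbocycle closes by exo attack on the C6 carbonyl (10-exo-trig, both reacting π bonds exocyclic to the new ring), and the γ-lactone closes by 5-exo-trig acyl substitution. C6 and C7 should arise anti (6,7-trans-lactone) because the allylchromium equilibrates by 1,3-metallotropy and reacts through the chair in which both ring branches (C5 on C6, C8 on C7) are equatorial; the face of the allyl unit is set by C8 (allylic 1,3-strain, H8 in the alkene plane, silyloxy group outside) and the face of the aldehyde by C5 (epoxide oxygen coordinated to chromium, attack from the H5 side, 5,6-syn). The step needs chemoselectivity for the allylic bromide over two enoates, the epoxide and the C9 acetate, secured by the mildness of divalent chromium, and ring closure over oligomerization, secured by slow addition and by the two cis elements (ring-cis C1=C10, cis-epoxide) that fold the chain; the C8 oxygen is kept as a silyl ether so that it is neither a leaving group for 1,4-elimination nor a competing lactonization nucleophile.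

Step 22
Reactants: 27 bis-silyl lactone
Product: 28 8-hydroxy lactone (C3 silyl ether retained)
Conditions: HF·pyridine, pyridine, THF, 0 °C
Reagents that add atoms: none
Why: Fluoride-mediated desilylation; the triethylsilyl ether should cleave much faster than the hindered tert-butyldimethylsilyl ether next to the quaternary C4, and the buffered non-basic medium avoids acetyl migration and translactonization.

Step 23
Reactants: 28 8-hydroxy lactone; 4 (2S,3S)-2,3-dimethyloxirane-2-carboxylic acid
Product: 30 3-O-tert-butyldimethylsilyl ether of the target, via mixed anhydride 29 (not isolated)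
Conditions: 4, 2,4,6-trichlorobenzoyl chloride, Et3N, THF, rt; then 28, DMAP, toluene, rt
Reagents that add atoms: none
Why: Yamaguchi esterification: the hindered acid is activated as the mixed anhydride and DMAP transfers the acyl group to the C8 hydroxyl; the stereocentres of the acid are not enolizable and should be kept.

Step 24
Reactants: 30 silyl-protected target
Product: 31 target
Conditions: HF·pyridine, pyridine, THF, 0 °C to rt
Reagents that add atoms: none
Why: Fluoride-mediated cleavage of the remaining silyl ether; buffered HF·pyridine should leave both epoxides, the esters and the α-methylene lactone untouched.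

**Compound list**

1 | angelic acid, (Z)-2-methylbut-2-enoic acid | C/C=C(/C)C(=O)O | starting material
2 | angelyl alcohol, (Z)-2-methylbut-2-en-1-ol | C/C=C(/C)CO | intermediate
3 | (2R,3S)-(2,3-dimethyloxiran-2-yl)methanol | OC[C@@]1(C)O[C@H]1C | intermediate
4 | (2S,3S)-2,3-dimethyloxirane-2-carboxylic acid (epoxyangelic acid) | OC(=O)[C@@]1(C)O[C@H]1C | intermediate
5 | but-2-yn-1-ol | CC#CCO | starting material
6 | sodium salt of the cyclic (Z)-alkenylalanate (five-membered ring O–Al–C=C–CH2, two 2-methoxyethoxy groups on Al), formed in the flask | CC1=CCO[Al-]1(OCCOC)OCCOC.[Na+] | intermediate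
7 | (Z)-3-iodobut-2-en-1-ol | OC/C=C(/C)I | intermediate
8 | (Z)-3-iodobut-2-enyl 4-methoxybenzyl ether | COc1ccc(COC/C=C(/C)I)cc1 | intermediate
9 | (Z)-vinyllithium from 8, formed in the flask | COc1ccc(COC/C=C(/C)[Li])cc1 | intermediate
10 | (Z)-4-[(4-methoxybenzyl)oxy]-2-methylbut-2-enal | COc1ccc(COC/C=C(/C)C=O)cc1 | intermediate
11 | (2Z,4R)-1-[(4-methoxybenzyl)oxy]-3-methylhepta-2,6-dien-4-ol | COc1ccc(COC/C=C(/C)[C@H](O)CC=C)cc1 | intermediate
12 | (1R)-1-[(2S,3R)-3-{[(4-methoxybenzyl)oxy]methyl}-2-methyloxiran-2-yl]but-3-en-1-ol | COc1ccc(COC[C@H]2O[C@@]2(C)[C@H](O)CC=C)cc1 | intermediate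
13 | tert-butyldimethylsilyl ether of 12 at the carbinol oxygen | COc1ccc(COC[C@H]2O[C@@]2(C)[C@H](O[Si](C)(C)C(C)(C)C)CC=C)cc1 | intermediate
14 | (3R)-3-(tert-butyldimethylsilyloxy)-3-(oxiranyl)propanal, oxirane and PMB ether as in 12 | COc1ccc(COC[C@H]2O[C@@]2(C)[C@H](O[Si](C)(C)C(C)(C)C)CC=O)cc1 | intermediate
15 | methyl (Z)-2-iodo-5-(tert-butyldimethylsilyloxy)-5-(oxiranyl)pent-2-enoate, oxirane and PMB ether as in 12 | COc1ccc(COC[C@H]2O[C@@]2(C)[C@H](O[Si](C)(C)C(C)(C)C)C/C=C(\I)C(=O)OC)cc1 | intermediate
16 | (E)-3-(tributylstannyl)prop-2-en-1-ol | CCCC[Sn](CCCC)(CCCC)/C=C/CO | starting material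
17 | methyl (2E)-2-[(E)-3-hydroxyprop-1-enyl]-5-(tert-butyldimethylsilyloxy)-5-(oxiranyl)pent-2-enoate (C9 cis to C2 on C1=C10) | COc1ccc(COC[C@H]2O[C@@]2(C)[C@H](O[Si](C)(C)C(C)(C)C)C/C=C(\C=C\CO)C(=O)OC)cc1 | intermediate
18 | (8S,9S)-8,9-epoxide of 17, [(2S,3S)-3-(hydroxymethyl)oxiran-2-yl] group on C10 | COc1ccc(COC[C@H]2O[C@@]2(C)[C@H](O[Si](C)(C)C(C)(C)C)C/C=C(\[C@@H]3O[C@H]3CO)C(=O)OC)cc1 | intermediate
19 | C7 aldehyde of 18 (3-formyloxiranyl group, same configuration) | COc1ccc(COC[C@H]2O[C@@]2(C)[C@H](O[Si](C)(C)C(C)(C)C)C/C=C(\[C@@H]3O[C@H]3C=O)C(=O)OC)cc1 | intermediate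
20 | Baylis–Hillman adduct of 19: C7 carbinol (both epimers) bearing the methyl acrylate unit C11(=C13H2)–C12 | COc1ccc(COC[C@H]2O[C@@]2(C)[C@H](O[Si](C)(C)C(C)(C)C)C/C=C(\[C@@H]3O[C@H]3C(O)C(=C)C(=O)OC)C(=O)OC)cc1 | intermediate
21 | (8S,9R)-9-acetoxy-7,8-dihydroxy compound from opening of 20 at C9 (C7 epimers) | COc1ccc(COC[C@H]2O[C@@]2(C)[C@H](O[Si](C)(C)C(C)(C)C)C/C=C(\[C@@H](OC(C)=O)[C@@H](O)C(O)C(=C)C(=O)OC)C(=O)OC)cc1 | intermediate
22 | (Z)-C7=C11 allylic bromide (CH2Br on C11 cis to C8), (8S,9R), free C8 hydroxyl | COc1ccc(COC[C@H]2O[C@@]2(C)[C@H](O[Si](C)(C)C(C)(C)C)C/C=C(\[C@@H](OC(C)=O)[C@@H](O)/C=C(\CBr)C(=O)OC)C(=O)OC)cc1 | intermediate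
23 | C8 O-triethylsilyl ether of 22 | COc1ccc(COC[C@H]2O[C@@]2(C)[C@H](O[Si](C)(C)C(C)(C)C)C/C=C(\[C@@H](OC(C)=O)[C@@H](O[Si](CC)(CC)CC)/C=C(\CBr)C(=O)OC)C(=O)OC)cc1 | intermediate
24 | C6 primary alcohol obtained from 23 by loss of the PMB group | OC[C@H]1O[C@@]1(C)[C@H](O[Si](C)(C)C(C)(C)C)C/C=C(\[C@@H](OC(C)=O)[C@@H](O[Si](CC)(CC)CC)/C=C(\CBr)C(=O)OC)C(=O)OC | intermediate
25 | seco aldehyde: C6 epoxy aldehyde of 24 with the C13 allylic bromide | O=C[C@H]1O[C@@]1(C)[C@H](O[Si](C)(C)C(C)(C)C)C/C=C(\[C@@H](OC(C)=O)[C@@H](O[Si](CC)(CC)CC)/C=C(\CBr)C(=O)OC)C(=O)OC | intermediate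
26 | ten-membered hydroxy ester: C6 hydroxyl, C7 bearing C(=CH2)CO2Me, other groups as in 27, formed in the flask | C=C(C(=O)OC)[C@@H]1[C@H](O[Si](CC)(CC)CC)[C@H](OC(C)=O)/C(C(=O)OC)=C\C[C@@H](O[Si](C)(C)C(C)(C)C)[C@]2(C)O[C@@H]2[C@H]1O | intermediate
27 | germacra-1(10),11(13)-dien-6,12-olide 14-methyl ester with 4,5-cis-epoxide, 9-acetate, 8-O-triethylsilyl and 3-O-tert-butyldimethylsilyl groups, configurations as in the target | C=C1C(=O)O[C@H]2[C@H]1[C@H](O[Si](CC)(CC)CC)[C@H](OC(C)=O)/C(C(=O)OC)=C\C[C@@H](O[Si](C)(C)C(C)(C)C)[C@]1(C)O[C@H]21 | intermediate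
28 | 8-hydroxy lactone obtained from 27 by loss of the triethylsilyl group | C=C1C(=O)O[C@H]2[C@H]1[C@H](O)[C@H](OC(C)=O)/C(C(=O)OC)=C\C[C@@H](O[Si](C)(C)C(C)(C)C)[C@]1(C)O[C@H]21 | intermediate
29 | mixed anhydride of 4 with 2,4,6-trichlorobenzoic acid, formed in the flask | O=C(OC(=O)[C@@]1(C)O[C@H]1C)c1c(Cl)cc(Cl)cc1Cl | intermediate
30 | 3-O-tert-butyldimethylsilyl ether of the target | C=C1C(=O)O[C@H]2[C@H]1[C@H](OC(=O)[C@@]1(C)O[C@H]1C)[C@H](OC(C)=O)/C(C(=O)OC)=C\C[C@@H](O[Si](C)(C)C(C)(C)C)[C@]1(C)O[C@H]21 | intermediate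
31 | target: methyl (1(10)E,3R,4S,5R,6S,7R,8S,9R)-9-acetoxy-8-{[(2S,3S)-2,3-dimethyloxirane-2-carbonyl]oxy}-4,5-epoxy-3-hydroxygermacra-1(10),11(13)-dien-6,12-olid-14-oate | C=C1C(=O)O[C@H]2[C@H]1[C@H](OC(=O)[C@@]1(C)O[C@H]1C)[C@H](OC(C)=O)/C(C(=O)OC)=C\C[C@@H](O)[C@]1(C)O[C@H]21 | target

**Step count**

Total step count: 24. Longest linear sequence: 21 steps (steps 4 to 24, from but-2-yn-1-ol).

**Steps most likely to fail**

Step 21. The ring closure may be outrun by intermolecular coupling to oligomers, by reductive 1,4-elimination across C13–C11=C7–C8 with loss of the silyloxy group, or it may take the wrong facial course. The fallback sets out from alcohol 24 and replaces the reducing metal by a preformed allyl metal. Hexabutylditin with Pd(PPh3)4 (cat.) in THF should exchange bromide for tin and give the allylic stannane F1. Dess–Martin oxidation (NaHCO3) should then give the stannyl aldehyde F2. InCl3 in ethyl acetate under high dilution (tin-to-indium exchange, cyclic six-membered transition state), followed by PPTS to complete lactonization, should close the ring and come back to the route at 27.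

Step 16. The opening may occur at C8 or in a conjugate sense at C1, the new acetyl group may migrate to the neighbouring free hydroxyls, and the titanium alkoxide may exchange ester groups. The fallback sets out from epoxy alcohol 18, where titanium chelates an unhindered primary carbinol. Ti(OiPr)4/AcOH should give the (8S,9R)-9-acetoxy-7,8-diol F3, and TESOTf/2,6-lutidine the bis(triethylsilyl) ether F4. Swern oxidation, which cleaves and oxidizes the primary triethylsilyl ether selectively, should give the α-silyloxy aldehyde F5. Addition of the [α-(methoxycarbonyl)vinyl]alane made from methyl propiolate, DIBAL-H and N-methylmorpholine N-oxide (a base-free equivalent of the Baylis–Hillman reaction, chosen because F5 carries a β-acetoxy group) should give the adduct F6. N-Bromosuccinimide/Me2S then comes back to the route at 23, which also bypasses the free γ-hydroxy bromide 22.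

Step 15. The amine-catalysed addition may be slow, and during that time the vinyl-epoxy aldehyde may be lost by amine-induced epoxide opening or self-condensation. The fallback sets out from aldehyde 19 and uses the preformed [α-(methoxycarbonyl)vinyl]diisobutylalane (methyl propiolate, DIBAL-H, N-methylmorpholine N-oxide, THF, 0 °C). This hydroalumination/1,2-addition sequence needs no amine and should be complete within hours; it comes back to the route at 20 and makes no new compound (F0).

**Further compounds**

F1 | step 21 | allylic stannane: compound 24 with the C13 bromide replaced by tributylstannyl | OC[C@H]1O[C@@]1(C)[C@H](O[Si](C)(C)C(C)(C)C)C/C=C(\[C@@H](OC(C)=O)[C@@H](O[Si](CC)(CC)CC)/C=C(\C[Sn](CCCC)(CCCC)CCCC)C(=O)OC)C(=O)OC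
F2 | step 21 | stannyl aldehyde: C6 aldehyde of F1 | O=C[C@H]1O[C@@]1(C)[C@H](O[Si](C)(C)C(C)(C)C)C/C=C(\[C@@H](OC(C)=O)[C@@H](O[Si](CC)(CC)CC)/C=C(\C[Sn](CCCC)(CCCC)CCCC)C(=O)OC)C(=O)OC
F3 | step 16 | (8S,9R)-9-acetoxy-7,8-diol from opening of 18 at C9 (C7 is CH2OH) | COc1ccc(COC[C@H]2O[C@@]2(C)[C@H](O[Si](C)(C)C(C)(C)C)C/C=C(\[C@@H](OC(C)=O)[C@@H](O)CO)C(=O)OC)cc1
F4 | step 16 | 7,8-bis(triethylsilyl) ether of F3 | COc1ccc(COC[C@H]2O[C@@]2(C)[C@H](O[Si](C)(C)C(C)(C)C)C/C=C(\[C@@H](OC(C)=O)[C@@H](O[Si](CC)(CC)CC)CO[Si](CC)(CC)CC)C(=O)OC)cc1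
F5 | step 16 | C7 aldehyde with C8 triethylsilyl ether and C9 acetate | COc1ccc(COC[C@H]2O[C@@]2(C)[C@H](O[Si](C)(C)C(C)(C)C)C/C=C(\[C@@H](OC(C)=O)[C@@H](O[Si](CC)(CC)CC)C=O)C(=O)OC)cc1
F6 | step 16 | C7 carbinol (both epimers) bearing the methyl acrylate unit, C8 triethylsilyl ether, C9 acetate | COc1ccc(COC[C@H]2O[C@@]2(C)[C@H](O[Si](C)(C)C(C)(C)C)C/C=C(\[C@@H](OC(C)=O)[C@@H](O[Si](CC)(CC)CC)C(O)C(=C)C(=O)OC)C(=O)OC)cc1
F0 | step 15 | none | none
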